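A direct plan would make the dihydrobenzofuran first and close the seven-membered ring last.
It would set the benzhydryl centre by aromatic Claisen rearrangement of the enantioenriched aryl allyl ether A1, trim the butenyl group by ozonolysis/reduction to the diarylethanol A2, cyclodehydrate to the trans-dihydrobenzofuran, attach a styryl arm by Suzuki coupling (stilbene A3), and let acid close the seven-membered ring by Friedel–Crafts attack of the resorcinol ring on the protonated stilbene (pentamethyl ether A4), before demethylation.
Weakest would be the thermal Claisen relay of chirality: near 200 °C a congested, stilbene-like allyl aryl ether would have to pass its carbinol configuration through a single chair, with two unlike ortho positions open and no way to correct the new centre afterwards.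
Next would be the ozonolysis/reduction: it would expose an electron-rich phenol to ozone, pass through an epimerisable α,α-diaryl ketone at the centre just set, and discard half of a four-carbon unit after five operations that yield only a diarylethanol.
Third would be the terminal cationic ring closure: the third stereocentre and the choice between seven-ring closure, indane formation and oligomerisation would rest on substrate bias alone, on the most precious material.

**Plan of the new route**
Labels: Ca = ArCH of the seven-membered ring, Cb = its CH2, Cc = the methine shared by the seven- and five-membered rings, Cd = OCH(Ar); ring A is the resorcinol ring that carries the furan oxygen, ring B the other one.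
Cuts: Cc–Cd (C–H insertion of a diaryl carbene); then both bonds that tie ring A into the seven-membered ring, ring A–Cc and ring A–Cb (aryne insertion into the C–C bond of an indanone β-keto ester); then Ca–ring B (Nazarov cyclisation).
Ring order: cyclopentanone first (a chiral catalyst sets Ca), two-carbon ring expansion to the seven-membered ring, dihydrofuran last.
Enabling feature: Cc is a diarylmethine flanked by rings A and B, so it can be a ketone and then a donor/donor carbene, and it lies 1,5 to Cd through two adjacent ring-A carbons and the ether oxygen, so all five furan atoms are in place before the C–C bond forms.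
No sigmatropic chirality relay, no ozonolysis next to a stereocentre and no cationic seven-ring closure occur: Ca comes from a catalyst, Cc from Ca through the pucker of the seven-membered ring, Cd from thermodynamic equilibration; the ester that polarises the Nazarov step and activates the C–C bond for insertion is removed afterwards.

Key step: step 12

The hand of the bis(oxazoline) in step 2 is chosen to give the (3S) indanone.
Locants: the tricyclic intermediates are named as dibenzo[a,d][7]annulenes, in which C-5 = Cc, C-10 = Cb, C-11 = Ca, C-1 to C-4 belong to ring B and C-6 to C-9 to ring A.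

**Route**

Step 1
Reactants: 1 ethyl 3-(3,5-dimethoxyphenyl)-3-oxopropanoate; 2 4-methoxybenzaldehyde
Product: 3 ethyl 2-(3,5-dimethoxybenzoyl)-3-(4-methoxyphenyl)prop-2-enoate (E/Z mixture)
Conditions: piperidine (10 mol %), AcOH (10 mol %), toluene, reflux, Dean–Stark
Reagents that add atoms: none
Why: Knoevenagel condensation of the doubly activated methylene of 1 with the aldehyde under piperidinium acetate catalysis with azeotropic removal of water; the alkene geometry is immaterial because the Lewis acid of step 2 equilibrates it.

Step 2
Reactants: 3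
Product: 4 ethyl (2R,3S)-4,6-dimethoxy-3-(4-methoxyphenyl)-1-oxo-2,3-dihydro-1H-indene-2-carboxylate (2,3-trans)
Conditions: Cu(OTf)2 (10 mol %), Ph-box (11 mol %, enantiomer as required for 3S), 4 Å MS, ClCH2CH2Cl, 60 °C
Reagents that add atoms: none
Why: Catalytic asymmetric Nazarov cyclisation of a polarised aryl vinyl β-keto ester: two-point binding of the 1,3-dicarbonyl to the chiral Cu(II)–bis(oxazoline) generates the pentadienyl cation, the 3,5-dimethoxyphenyl ring closes through its carbon ortho to the acyl group (ortho/para to both methoxy groups) onto the anisyl-stabilised β-carbon in a conrotatory 4π electrocyclisation whose sense the ligand dictates, which sets Ca (3S), and rearomatisation followed by thermodynamic protonation places the ester trans (2R).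

Step 3
Reactants: 5 3,5-dimethoxyphenol; 6 isopropyl isocyanate
Product: 7 3,5-dimethoxyphenyl N-isopropylcarbamate
Conditions: Et3N (20 mol %), CH2Cl2, rt
Reagents that add atoms: none
Why: Base-catalysed addition of the phenol to the isocyanate (carbamoylation) installs a group that directs ortho-metalation strongly and can later be cleaved under mild conditions.

Step 4
Reactants: 7
Product: 10 3,5-dimethoxy-2-(trimethylsilyl)phenyl N-isopropylcarbamate, via N-silyl carbamate 8 (not isolated), via C-silylated N-silyl carbamate 9 (not isolated)
Conditions: TBSOTf (1.1 equiv), TMEDA (1.1 equiv), Et2O, 0 °C to rt; then TMEDA (2 equiv), n-BuLi (2 equiv), −78 °C; TMSCl (3 equiv), −78 °C to rt; aq. NaHSO4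
Reagents that add atoms: chlorotrimethylsilane, C[Si](C)(C)Cl
Why: Directed ortho-metalation: the carbamate, N-silylated in the flask, and the flanking methoxy group together direct n-BuLi to the carbon between them (the two such positions are equivalent by symmetry), TMSCl traps the aryllithium, and the N–Si bond is hydrolysed on work-up.

Step 5
Reactants: 10
Product: 12 3,5-dimethoxy-2-(trimethylsilyl)phenyl trifluoromethanesulfonate, via 3,5-dimethoxy-2-(trimethylsilyl)phenol 11 (not isolated)
Conditions: Et2NH (1.2 equiv), DBU (1.5 equiv), MeCN, 40 °C; then PhNTf2 (1.5 equiv), rt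
Reagents that add atoms: N-phenylbis(trifluoromethanesulfonimide), O=S(=O)(N(c1ccccc1)S(=O)(=O)C(F)(F)F)C(F)(F)F
Why: DBU-induced E1cB cleavage of the N–H carbamate releases the phenoxide (diethylamine scavenges the isocyanate), which is triflated in the same flask to give the o-silylaryl triflate aryne precursor.

Step 6
Reactants: 4; 12
Product: 14 ethyl (11S)-1,3,6,8-tetramethoxy-11-(4-methoxyphenyl)-5-oxo-10,11-dihydro-5H-dibenzo[a,d][7]annulene-10-carboxylate (C-10 epimers), via 3,5-dimethoxybenzyne 13 (not isolated)
Conditions: CsF (2.5 equiv), MeCN, 80 °C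
Reagents that add atoms: none
Why: Aryne acyl-alkylation (formal insertion of the aryne into the C1–C2 σ-bond of the β-keto ester): fluoride liberates 13, the enolate carbon adds to the aryne carbon remote from the adjacent methoxy group so that the aryl anion arises next to that methoxy group, this anion closes on the ketone to a benzocyclobutenoxide, and retro-aldol fragmentation expands the five-membered ring by two carbons to the dibenzo-fused seven-membered ring; Ca is not involved and the new centre at C-10 is of no consequence.

Step 7
Reactants: 14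
Product: 15 (11S)-1,3,6,8-tetramethoxy-11-(4-methoxyphenyl)-5-oxo-10,11-dihydro-5H-dibenzo[a,d][7]annulene-10-carboxylic acid (C-10 epimers)
Conditions: LiOH·H2O (5 equiv), THF/MeOH/H2O (2:1:1), 50 °C; then 1 M HCl
Reagents that add atoms: lithium hydroxide, [Li+].[OH-]
Why: Saponification of the ethyl ester by acyl–oxygen cleavage; epimerisation at the acidic C-10 is irrelevant because that centre is removed in step 8.

Step 8
Reactants: 15
Product: 16 (11S)-1,3,6,8-tetramethoxy-11-(4-methoxyphenyl)-10,11-dihydro-5H-dibenzo[a,d][7]annulen-5-one
Conditions: 9-mesityl-10-phenylacridinium tetrafluoroborate (5 mol %), PhSSPh (10 mol %), i-Pr2NEt (20 mol %), CF3CH2OH, 450 nm LEDs, rt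
Reagents that add atoms: none
Why: Organophotoredox hydrodecarboxylation: the excited acridinium oxidises the carboxylate, loss of CO2 gives the secondary benzylic radical at C-10, and thiophenol formed from the disulfide transfers a hydrogen atom, which leaves the CH2 group of the target and does not touch the ketone or Ca.

Step 9
Reactants: 16
Product: 17 (11S)-6-hydroxy-1,3,8-trimethoxy-11-(4-methoxyphenyl)-10,11-dihydro-5H-dibenzo[a,d][7]annulen-5-one
Conditions: BCl3 (1.5 equiv), CH2Cl2, −78 to 0 °C; H2O
Reagents that add atoms: none
Why: Chelation-controlled mono-demethylation: BCl3 is held between the ketone oxygen and the only methoxy group ortho to the carbonyl (C-6), so chloride should cleave this methyl ether alone among five.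

Step 10
Reactants: 17; 18 4-(benzyloxy)benzyl chloride
Product: 19 (11S)-6-{[4-(benzyloxy)phenyl]methoxy}-1,3,8-trimethoxy-11-(4-methoxyphenyl)-10,11-dihydro-5H-dibenzo[a,d][7]annulen-5-one
Conditions: K2CO3 (2 equiv), n-Bu4NI (10 mol %), DMF, 60 °C
Reagents that add atoms: none
Why: Williamson etherification of the hydrogen-bonded ortho-hydroxy ketone with a reactive benzylic chloride under iodide catalysis places the future Cd and its aryl group on the oxygen next to the ketone.

Step 11
Reactants: 19
Product: 20 hydrazone of ketone 19 (E/Z mixture)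
Conditions: N2H4·H2O (20 equiv), AcOH (1 equiv), n-BuOH, 110 °C
Reagents that add atoms: hydrazine (as the hydrate), NN
Why: Acid-catalysed condensation of the diaryl ketone with hydrazine (hydrazone formation), driven by heat because the carbonyl is hindered and electron-rich, with the large excess of hydrazine suppressing azine formation.

Step 12
Reactants: 20
Product: 22 O-benzyl-tetra-O-methyl-ampelopsin B (benzyl ether on the Cd aryl; methyl ethers on rings A and B and on the Ca aryl; Ca S; Cc S; Cd epimers), via diazo compound 21 (not isolated)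
Conditions: MnO2 (8 equiv), CH2Cl2, 0 °C; filtration through Celite; filtrate added slowly to Rh2(OAc)4 (2 mol %), CH2Cl2, 0 °C to rt
Reagents that add atoms: none
Why: Activated MnO2 dehydrogenates the hydrazone to the diaryldiazomethane 21, which loses N2 on Rh2(OAc)4 to give a donor/donor rhodium carbene at Cc; the electrophilic carbene carbon takes the hydridic O-benzylic C–H bond held 1,5 to it on ring A through a three-centre, hydride-shift-like transition state, forming the Cc–Cd bond and placing that hydrogen on Cc. The closest known reaction type is the Rh(II)-catalysed intramolecular C–H insertion of diaryl carbenes generated from 2-(benzyloxy)benzophenone hydrazones, which gives 2,3-diaryl-2,3-dihydrobenzofurans. The dihydrofuran is closed by 1,5-insertion (ring atoms: Cc, two adjacent carbons of ring A, the ether oxygen, Cd). Cc is controlled by Ca through the pucker of the seven-membered ring: the conformer with the Ca aryl pseudo-axial avoids A(1,3) strain with the C-1 methoxy group of ring B, the insertion freezes that pucker with Cd in the plane of ring A (pseudo-equatorial), and the hydrogen on Cc therefore ends pseudo-axial on the face of the Ca aryl, which is the relative configuration of the target; Cd may arise as either epimer and is corrected in step 13. The selectivity needed is insertion before azine formation or carbene dimerisation, and it is secured by the lack of any hydrogen on the carbons next to the carbene, by the doubly activated (α-oxygen, p-alkoxybenzylic) C–H bond in a five-ring relationship and by slow addition of the diazo solution to the catalyst; the other benzyl ether cannot reach the carbene.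

Step 13
Reactants: 22
Product: 24 ampelopsin B, via pentaphenol epimer mixture 23 (not isolated)
Conditions: BBr3 (12 equiv), CH2Cl2, −78 to 0 °C; then MeOH, 0 °C to rt (HBr/MeOH formed in the flask, held until the Cd epimers have converged); H2O
Reagents that add atoms: none
Why: BBr3 cleaves the four aryl methyl ethers and the benzyl ether (Lewis acid–base complexation, then bromide attack at the alkyl carbon), and the methanolic HBr formed on quenching reversibly opens the dihydrofuran at Cd through the p-hydroxybenzyl cation/quinone methide and recloses it to the more stable 2,3-trans isomer, which sets Cd (S), while Ca and Cc are not part of this equilibrium.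

**Compound list**
1 | ethyl 3-(3,5-dimethoxyphenyl)-3-oxopropanoate | CCOC(=O)CC(=O)c1cc(OC)cc(OC)c1 | starting material
2 | 4-methoxybenzaldehyde | COc1ccc(C=O)cc1 | starting material
3 | ethyl 2-(3,5-dimethoxybenzoyl)-3-(4-methoxyphenyl)prop-2-enoate (E/Z mixture) | CCOC(=O)C(=Cc1ccc(OC)cc1)C(=O)c1cc(OC)cc(OC)c1 | intermediate
4 | ethyl (2R,3S)-4,6-dimethoxy-3-(4-methoxyphenyl)-1-oxo-2,3-dihydro-1H-indene-2-carboxylate | COc1ccc(cc1)[C@H]1c2c(OC)cc(OC)cc2C(=O)[C@@H]1C(=O)OCC | intermediate
5 | 3,5-dimethoxyphenol | COc1cc(O)cc(OC)c1 | starting material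
6 | isopropyl isocyanate | CC(C)N=C=O | starting material
7 | 3,5-dimethoxyphenyl N-isopropylcarbamate | COc1cc(OC(=O)NC(C)C)cc(OC)c1 | intermediate
8 | 3,5-dimethoxyphenyl N-(tert-butyldimethylsilyl)-N-isopropylcarbamate | COc1cc(OC(=O)N(C(C)C)[Si](C)(C)C(C)(C)C)cc(OC)c1 | intermediate (not isolated)
9 | 3,5-dimethoxy-2-(trimethylsilyl)phenyl N-(tert-butyldimethylsilyl)-N-isopropylcarbamate | COc1cc(OC)c([Si](C)(C)C)c(OC(=O)N(C(C)C)[Si](C)(C)C(C)(C)C)c1 | intermediate (not isolated)
10 | 3,5-dimethoxy-2-(trimethylsilyl)phenyl N-isopropylcarbamate | COc1cc(OC)c([Si](C)(C)C)c(OC(=O)NC(C)C)c1 | intermediate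
11 | 3,5-dimethoxy-2-(trimethylsilyl)phenol | COc1cc(OC)c([Si](C)(C)C)c(O)c1 | intermediate (not isolated)
12 | 3,5-dimethoxy-2-(trimethylsilyl)phenyl trifluoromethanesulfonate | COc1cc(OC)c([Si](C)(C)C)c(OS(=O)(=O)C(F)(F)F)c1 | intermediate
13 | 3,5-dimethoxybenzyne | COC1=CC(OC)=CC#C1 | intermediate (not isolated)
14 | ethyl (11S)-1,3,6,8-tetramethoxy-11-(4-methoxyphenyl)-5-oxo-10,11-dihydro-5H-dibenzo[a,d][7]annulene-10-carboxylate (C-10 epimers) | COc1ccc(cc1)[C@H]1c2c(OC)cc(OC)cc2C(=O)c2c(OC)cc(OC)cc2C1C(=O)OCC | intermediate
15 | (11S)-1,3,6,8-tetramethoxy-11-(4-methoxyphenyl)-5-oxo-10,11-dihydro-5H-dibenzo[a,d][7]annulene-10-carboxylic acid (C-10 epimers) | COc1ccc(cc1)[C@H]1c2c(OC)cc(OC)cc2C(=O)c2c(OC)cc(OC)cc2C1C(=O)O | intermediate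
16 | (11S)-1,3,6,8-tetramethoxy-11-(4-methoxyphenyl)-10,11-dihydro-5H-dibenzo[a,d][7]annulen-5-one | COc1ccc(cc1)[C@H]1c2c(OC)cc(OC)cc2C(=O)c2c(OC)cc(OC)cc2C1 | intermediate
17 | (11S)-6-hydroxy-1,3,8-trimethoxy-11-(4-methoxyphenyl)-10,11-dihydro-5H-dibenzo[a,d][7]annulen-5-one | COc1ccc(cc1)[C@H]1c2c(OC)cc(OC)cc2C(=O)c2c(O)cc(OC)cc2C1 | intermediate
18 | 4-(benzyloxy)benzyl chloride | ClCc1ccc(OCc2ccccc2)cc1 | starting material
19 | (11S)-6-{[4-(benzyloxy)phenyl]methoxy}-1,3,8-trimethoxy-11-(4-methoxyphenyl)-10,11-dihydro-5H-dibenzo[a,d][7]annulen-5-one | COc1ccc(cc1)[C@H]1c2c(OC)cc(OC)cc2C(=O)c2c(OCc3ccc(OCc4ccccc4)cc3)cc(OC)cc2C1 | intermediate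
20 | hydrazone of 19 (E/Z mixture) | COc1ccc(cc1)[C@H]1c2c(OC)cc(OC)cc2C(=NN)c2c(OCc3ccc(OCc4ccccc4)cc3)cc(OC)cc2C1 | intermediate
21 | (11S)-6-{[4-(benzyloxy)phenyl]methoxy}-5-diazo-1,3,8-trimethoxy-11-(4-methoxyphenyl)-10,11-dihydro-5H-dibenzo[a,d][7]annulene | COc1ccc(cc1)[C@H]1c2c(OC)cc(OC)cc2C(=[N+]=[N-])c2c(OCc3ccc(OCc4ccccc4)cc3)cc(OC)cc2C1 | intermediate (not isolated)
22 | O-benzyl-tetra-O-methyl-ampelopsin B (benzyl ether on the Cd aryl; Ca S; Cc S; Cd epimers) | COc1ccc([C@@H]2Cc3cc(OC)cc4c3[C@H](c3cc(OC)cc(OC)c32)C(c2ccc(OCc5ccccc5)cc2)O4)cc1 | intermediate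
23 | ampelopsin B as a mixture of Cd epimers | Oc1ccc([C@@H]2Cc3cc(O)cc4c3[C@H](c3cc(O)cc(O)c32)C(c2ccc(O)cc2)O4)cc1 | intermediate (not isolated)
24 | ampelopsin B | Oc1ccc([C@@H]2Cc3cc(O)cc4c3[C@H](c3cc(O)cc(O)c32)[C@@H](c2ccc(O)cc2)O4)cc1 | target

**Totals**
Total steps: 13. Longest linear sequence: 11 steps, from 3,5-dimethoxyphenol through the aryne precursor (5 → 7 → 10 → 12 → 14 → 15 → 16 → 17 → 19 → 20 → 22 → 24; steps 3 to 13). The indanone branch (1 → 3 → 4; steps 1 and 2) joins at step 6.

**Steps most likely to fail**

Step 12. Facial control at Cc by the ring pucker may prove incomplete, or the diaryldiazomethane may be lost to azine before the carbene inserts.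

Step 6. The aryl anion formed after enolate addition may be protonated before it closes on the ketone (plain α-arylation), or the enolate may add through oxygen, so that no C–C cleavage occurs. The fallback sets out from 4 and comes back at acid 15, making the two ring-A bonds one after the other. Pd-catalysed α-arylation of 4 with 1-bromo-3,5-dimethoxybenzene (Pd(OAc)2, t-Bu3P, K3PO4, toluene) would give the α-aryl β-keto ester F1. Sodium ethoxide would open this non-enolisable β-keto ester by retro-Claisen cleavage of the C1–C2 bond, and aqueous KOH in the same flask would hydrolyse both esters to the diacid F2. TFAA would then close the seven-membered ring by Friedel–Crafts acylation of ring A, at its carbon ortho to Cb and ortho/para to the methoxy groups, by the benzoic acid, which gives 15.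

Step 2. Asymmetric induction in the electrocyclisation may be insufficient because a ligand-free Lewis acid or Brønsted acid pathway competes. The fallback sets out from 4 of insufficient enantiomeric purity and comes back at 4, setting Ca by hydride delivery instead of by ring closure. DDQ (dioxane, 80 °C) would dehydrogenate the β-keto ester to the achiral indenone ester F3. Copper hydride conjugate reduction with a chiral bisphosphine (Cu(OAc)2, DTBM-SEGPHOS in the hand that gives 3S, PMHS, t-BuOH, toluene) followed by thermodynamic protonation would return trans-4.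

**Further compounds**
F1 | step 6 | ethyl (3S)-2-(3,5-dimethoxyphenyl)-4,6-dimethoxy-3-(4-methoxyphenyl)-1-oxo-2,3-dihydro-1H-indene-2-carboxylate | COc1ccc(cc1)[C@H]1c2c(OC)cc(OC)cc2C(=O)C1(c1cc(OC)cc(OC)c1)C(=O)OCC
F2 | step 6 | 2-[(1S)-2-carboxy-2-(3,5-dimethoxyphenyl)-1-(4-methoxyphenyl)ethyl]-3,5-dimethoxybenzoic acid | COc1ccc(cc1)[C@@H](c1c(OC)cc(OC)cc1C(=O)O)C(c1cc(OC)cc(OC)c1)C(=O)O
F3 | step 2 | ethyl 4,6-dimethoxy-3-(4-methoxyphenyl)-1-oxo-1H-indene-2-carboxylate | CCOC(=O)C1=C(c2ccc(OC)cc2)c2c(OC)cc(OC)cc2C1=O
A1 | direct plan | 1-bromo-3-methoxy-5-{[(2R,3Z)-4-(3,5-dimethoxyphenyl)-3-(4-methoxyphenyl)but-3-en-2-yl]oxy}benzene | C[C@@H](Oc1cc(Br)cc(OC)c1)/C(c1ccc(OC)cc1)=C\c1cc(OC)cc(OC)c1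
A2 | direct plan | 3-bromo-2-[(1S)-1-(3,5-dimethoxyphenyl)-2-hydroxy-2-(4-methoxyphenyl)ethyl]-5-methoxyphenol | COc1ccc(cc1)C(O)[C@@H](c1cc(OC)cc(OC)c1)c1c(Br)cc(OC)cc1O
A3 | direct plan | (2S,3S)-3-(3,5-dimethoxyphenyl)-6-methoxy-2-(4-methoxyphenyl)-4-[(E)-2-(4-methoxyphenyl)ethenyl]-2,3-dihydro-1-benzofuran | COc1ccc(cc1)[C@H]1Oc2cc(OC)cc(/C=C/c3ccc(OC)cc3)c2[C@@H]1c1cc(OC)cc(OC)c1
A4 | direct plan | pentamethyl ampelopsin B | COc1ccc([C@@H]2Cc3cc(OC)cc4c3[C@H](c3cc(OC)cc(OC)c32)[C@@H](c2ccc(OC)cc2)O4)cc1
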